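## Retrosynthetic overview

1. 13 ⇐ 12: the δ-lactone (O6–C5) is closed last. Acid protonates the C5=C9 methyl enol ether of cycloheptadienone 12 at C9 and the tert-butyl ester on C1 captures the C5 oxocarbenium ion (sets C9 and C5, fixes C1). Target numbering, kept for the same atoms in all precursors: C1 bridgehead CH, C2 ketone, C3 (allyl), C4 =CH, C5 ketal bridgehead, O6, C7 lactone C=O, C8 (aryl), C9 (methyl).
2. 12 ⇐ 11 (key): the carbocycle C1–C2–C3–C4–C5–C9–C8 is made by a Pd(0)-catalysed formal Claisen ring expansion of the five-membered 2,5-dihydrofuran ring (O, C2, C3, C4, C5) of 11. O–C5 is broken, C1–C8 is made, the ring oxygen becomes the C2 ketone oxygen, C5 stays as the methyl enol ether, and the C5 configuration is relayed to C8.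
3. Enabling feature: the cis-ene-1,4-dione array C2(=O)–C3=C4–C5(OMe)(O) of the seven-membered carbocycle is an oxidised furan. With C1 (α to the ester) as exocyclic enol-ether carbon on C2 and the C9=C8 arylpropenyl group on the ketal carbon C5, the ring oxygen lies inside an allyl vinyl ether C1=C2–O–C5–C9=C8.
4. 11 ⇐ 8: anodic 2,5-dimethoxylation of the furan, loss of methanol across C1–C2, resolution of the C5 ketal. 8 ⇐ 2,3-dibromofuran 4 by three site-selective couplings (C2: Reformatsky reagent; C3: allylstannane; C5: bromination, then Suzuki coupling with alkenylboronate 3 from aryl iodide 1).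
5. Order of rings: furan (bought) → 2,5-dihydrofuran ketal → seven-membered carbocycle (ring expansion, heterocycle consumed) → bridging six-membered lactone, which completes the 6-oxabicyclo[3.2.2]nonane.

Key step: step 9

Remark: 1, 4 and the reagents named in the steps are taken as purchasable; the absolute configuration of resolved 11 has to be assigned (VCD, or correlation with 13) before it is carried on.

## Route

Step 1
Reactants: 1 5-iodo-1,2,3-trimethoxybenzene
Product: 2 1,2,3-trimethoxy-5-(prop-1-yn-1-yl)benzene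
Conditions: propyne (1 M in THF, 2 equiv), PdCl2(PPh3)2 (2 mol %), CuI (4 mol %), Et3N, THF, rt
Reagents that add atoms: propyne (CC#C)
Why: Sonogashira coupling of an aryl iodide with a terminal alkyne; no stereocentre is formed.

Step 2
Reactants: 2 1,2,3-trimethoxy-5-(prop-1-yn-1-yl)benzene
Product: 3 4,4,5,5-tetramethyl-2-[(1Z)-1-(3,4,5-trimethoxyphenyl)prop-1-en-2-yl]-1,3,2-dioxaborolane
Conditions: B2pin2 (1.1 equiv), CuCl (5 mol %), Xantphos (5 mol %), NaOt-Bu (10 mol %), MeOH (2 equiv), THF, rt
Reagents that add atoms: bis(pinacolato)diboron (CC1(C)OB(OC1(C)C)B1OC(C)(C)C(C)(C)O1)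
Why: Copper-catalysed formal hydroboration (syn-borylcupration, then protonation by methanol) should place copper on the aryl-bearing carbon and boron on the methyl-bearing carbon, and the syn addition fixes aryl trans to boron, the geometry that becomes the (E)-arylpropenyl group.

Step 3
Reactants: 4 2,3-dibromofuran
Product: 5 tert-butyl 2-(3-bromofuran-2-yl)acetate
Conditions: BrZnCH2CO2t-Bu (0.5 M in Et2O, 1.1 equiv), Pd(dba)2 (2 mol %), Q-Phos (2 mol %), THF, 25 °C
Reagents that add atoms: (2-tert-butoxy-2-oxoethyl)zinc bromide (CC(C)(C)OC(=O)C[Zn]Br)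
Why: Palladium-catalysed coupling of a Reformatsky reagent with a heteroaryl bromide (Negishi-type ester α-arylation); oxidative addition should be faster at the C–Br bond next to the ring oxygen, so only that position is substituted.

Step 4
Reactants: 5 tert-butyl 2-(3-bromofuran-2-yl)acetate
Product: 6 tert-butyl 2-[3-(prop-2-en-1-yl)furan-2-yl]acetate
Conditions: allylSnBu3 (1.2 equiv), Pd2(dba)3 (2 mol %), P(t-Bu)3·HBF4 (8 mol %), CsF (2.2 equiv), dioxane, 80 °C
Reagents that add atoms: allyltributylstannane (C=CC[Sn](CCCC)(CCCC)CCCC)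
Why: Stille coupling of the remaining electron-rich 3-bromofuran under fluoride activation, neutral enough to leave the acidic CH2CO2t-Bu group alone and to keep the alkene terminal.

Step 5
Reactants: 6 tert-butyl 2-[3-(prop-2-en-1-yl)furan-2-yl]acetate
Product: 7 tert-butyl 2-[5-bromo-3-(prop-2-en-1-yl)furan-2-yl]acetate
Conditions: NBS (1.02 equiv), DMF, −30 → 0 °C, dark; used at once
Reagents that add atoms: N-bromosuccinimide (BrN1C(=O)CCC1=O)
Why: Electrophilic bromination at the only free α-position of the furan, which at low temperature is far more nucleophilic than the allyl group.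

Step 6
Reactants: 7 tert-butyl 2-[5-bromo-3-(prop-2-en-1-yl)furan-2-yl]acetate, 3 4,4,5,5-tetramethyl-2-[(1Z)-1-(3,4,5-trimethoxyphenyl)prop-1-en-2-yl]-1,3,2-dioxaborolane
Product: 8 tert-butyl 2-[3-(prop-2-en-1-yl)-5-[(1E)-1-(3,4,5-trimethoxyphenyl)prop-1-en-2-yl]furan-2-yl]acetate
Conditions: Pd(dppf)Cl2·CH2Cl2 (5 mol %), K3PO4 (3 equiv), THF/H2O 10:1, 50 °C
Reagents that add atoms: none
Why: Suzuki–Miyaura coupling of the 2-bromofuran with the alkenylboronate with retention of alkene geometry, so that aryl ends trans to the furan (E).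

Step 7
Reactants: 8 tert-butyl 2-[3-(prop-2-en-1-yl)-5-[(1E)-1-(3,4,5-trimethoxyphenyl)prop-1-en-2-yl]furan-2-yl]acetate
Product: 10 tert-butyl (2Z)-2-[5-methoxy-3-(prop-2-en-1-yl)-5-[(1E)-1-(3,4,5-trimethoxyphenyl)prop-1-en-2-yl]furan-2(5H)-ylidene]acetate (racemic), via 2,5-dimethoxy-2,5-dihydrofuran bis-ketal 9 (not isolated)
Conditions: (a) graphite anode, Pt cathode, undivided cell, MeOH, Et4NOTs (0.05 M), 2,6-lutidine (0.2 equiv), −20 °C, constant current, 2.2 F mol⁻¹; (b) concentrate, then TMSOTf (1.2 equiv), i-Pr2NEt (2 equiv), CH2Cl2, −78 → −30 °C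
Reagents that add atoms: methanol (CO)
Why: Electrochemical Clauson-Kaas 2,5-dimethoxylation should give bis-ketal 9 (ketal formation at C5 is reversible and favoured over attack at the benzylic terminus by anomeric stabilisation), and the silyl triflate/amine ketal-to-enol-ether elimination can lose methanol only across C1–C2, the one ketal carbon with an acidic α-CH2, giving the (Z)-β-alkoxyacrylate with the ester away from the C3 allyl group; C5 is formed as the racemate.

Step 8
Reactants: 10 tert-butyl (2Z)-2-[5-methoxy-3-(prop-2-en-1-yl)-5-[(1E)-1-(3,4,5-trimethoxyphenyl)prop-1-en-2-yl]furan-2(5H)-ylidene]acetate (racemic)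
Product: 11 tert-butyl (2Z)-2-[(5R)-5-methoxy-3-(prop-2-en-1-yl)-5-[(1E)-1-(3,4,5-trimethoxyphenyl)prop-1-en-2-yl]furan-2(5H)-ylidene]acetate
Conditions: preparative SFC, immobilised amylose tris(3,5-dimethylphenylcarbamate) phase, CO2/i-PrOH, 35 °C; the (5R) enantiomer is collected, the (5S) enantiomer is kept apart
Reagents that add atoms: none
Why: Resolution by chromatography on a chiral stationary phase; the C5 ketal is configurationally stable in neutral media, and only the (5R) enantiomer has the configuration that step 9 relays to C8.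

Step 9
Reactants: 11 tert-butyl (2Z)-2-[(5R)-5-methoxy-3-(prop-2-en-1-yl)-5-[(1E)-1-(3,4,5-trimethoxyphenyl)prop-1-en-2-yl]furan-2(5H)-ylidene]acetate
Product: 12 tert-butyl (2R)-4-methoxy-3-methyl-7-oxo-6-(prop-2-en-1-yl)-2-(3,4,5-trimethoxyphenyl)cyclohepta-3,5-diene-1-carboxylate (epimers at the carboxyl-bearing carbon, interconverting)
Conditions: Pd2(dba)3·CHCl3 (2.5 mol %), PPh3 (12 mol %), degassed toluene, 25–40 °C
Reagents that add atoms: none
Why: Proposed new method: Pd(0) should ionise the doubly allylic, methoxy-stabilised O–C5 bond of 11 with inversion to a zwitterionic 1-methoxy-π-allylpalladium/β-keto ester enolate, whose carbon C1 then attacks the far, benzylic allyl terminus C8 anti to palladium, so that O–C5 is exchanged for C1–C8 in a formal [3,3] shift and the five-membered ring (O, C2, C3, C4, C5) becomes the seven-membered carbocycle (C1–C5, C9, C8). The closest known reaction type is the Pd(0)-catalysed O-to-C allyl shift of 5-vinyl-2-(alkoxycarbonylmethylene)tetrahydrofurans, which gives cyclopentanones or, by attack at the far terminus, cyclohept-4-enones (formal Claisen ring expansion); new here are the ketal carbon as ionising centre and the unsaturated, furan-derived ring. The carbocycle is closed by intramolecular C-allylation of the tethered enolate at the distal allyl terminus (1,3-transposition, ring enlarged by two atoms), and the tether admits only the allyl rotamer with C4 cis to C8, which gives the cis C5=C9 ring alkene. C8 is set by double inversion (net retention): C1–C8 forms on the allyl face that the ring oxygen left, so (5R)-11 with the (E)-arylpropenyl group (aryl syn on the allyl unit) should give (R) at C8, while C1 stays epimerisable as a β-keto ester and is fixed only in step 10. The step needs C- over O-alkylation and distal (seven-ring) over proximal (five-ring, Piancatelli-type cyclopentenone) attack: the proximal terminus is fully substituted and carries OMe, its C-alkylation product keeps a push–pull C–C bond that can re-ionise, and the conjugated dienone 12 is the thermodynamic sink. Mild temperature is chosen because a purely thermal Claisen rearrangement is disfavoured stereoelectronically in the flat dihydrofuran (O–C5 lies near the nodal plane of the C1=C2 π bond) and would invite 1,5-hydrogen shifts and 4π closure.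

Step 10
Reactants: 12 tert-butyl (2R)-4-methoxy-3-methyl-7-oxo-6-(prop-2-en-1-yl)-2-(3,4,5-trimethoxyphenyl)cyclohepta-3,5-diene-1-carboxylate
Product: 13 (1R,5S,8R,9R)-5-methoxy-9-methyl-3-(prop-2-en-1-yl)-8-(3,4,5-trimethoxyphenyl)-6-oxabicyclo[3.2.2]non-3-ene-2,7-dione
Conditions: HNTf2 (10 mol %), 4 Å MS, CH2Cl2, −40 → 0 °C
Reagents that add atoms: none
Why: Acid-catalysed alkoxy-lactonisation of an enol ether with dealkylation of the tert-butyl ester (the cation-capture type known from lactonisations of tert-butyl esters): reversible protonation at C9 gives the C5 oxocarbenium ion, the ester carbonyl oxygen on C1 closes the six-membered lactone across the ring and isobutene leaves; C1 epimerises through the enol, so the bicycle with the larger aryl group pseudo-equatorial (syn to the lactone bridge) should be selected, protonation of C9 from the open convex face puts methyl trans to aryl and syn to the enone bridge, and the bridge itself dictates (5S) and (1R).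

## Compound list

1 | 5-iodo-1,2,3-trimethoxybenzene | COc1cc(I)cc(OC)c1OC | starting material
2 | 1,2,3-trimethoxy-5-(prop-1-yn-1-yl)benzene | CC#Cc1cc(OC)c(OC)c(OC)c1 | intermediate
3 | 4,4,5,5-tetramethyl-2-[(1Z)-1-(3,4,5-trimethoxyphenyl)prop-1-en-2-yl]-1,3,2-dioxaborolane | C/C(B1OC(C)(C)C(C)(C)O1)=C\c1cc(OC)c(OC)c(OC)c1 | intermediate
4 | 2,3-dibromofuran | Brc1ccoc1Br | starting material
5 | tert-butyl 2-(3-bromofuran-2-yl)acetate | CC(C)(C)OC(=O)Cc1occc1Br | intermediate
6 | tert-butyl 2-[3-(prop-2-en-1-yl)furan-2-yl]acetate | CC(C)(C)OC(=O)Cc1occc1CC=C | intermediate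
7 | tert-butyl 2-[5-bromo-3-(prop-2-en-1-yl)furan-2-yl]acetate | CC(C)(C)OC(=O)Cc1oc(Br)cc1CC=C | intermediate
8 | tert-butyl 2-[3-(prop-2-en-1-yl)-5-[(1E)-1-(3,4,5-trimethoxyphenyl)prop-1-en-2-yl]furan-2-yl]acetate | CC(C)(C)OC(=O)Cc1oc(cc1CC=C)/C(C)=C/c1cc(OC)c(OC)c(OC)c1 | intermediate
9 | tert-butyl 2-[2,5-dimethoxy-3-(prop-2-en-1-yl)-5-[(1E)-1-(3,4,5-trimethoxyphenyl)prop-1-en-2-yl]-2,5-dihydrofuran-2-yl]acetate (cis/trans mixture, racemic) | COC1(CC(=O)OC(C)(C)C)OC(OC)(C=C1CC=C)/C(C)=C/c1cc(OC)c(OC)c(OC)c1 | intermediate (not isolated)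
10 | tert-butyl (2Z)-2-[5-methoxy-3-(prop-2-en-1-yl)-5-[(1E)-1-(3,4,5-trimethoxyphenyl)prop-1-en-2-yl]furan-2(5H)-ylidene]acetate (racemic) | O1C(OC)(C=C(CC=C)/C1=C/C(=O)OC(C)(C)C)/C(C)=C/c1cc(OC)c(OC)c(OC)c1 | intermediate
11 | tert-butyl (2Z)-2-[(5R)-5-methoxy-3-(prop-2-en-1-yl)-5-[(1E)-1-(3,4,5-trimethoxyphenyl)prop-1-en-2-yl]furan-2(5H)-ylidene]acetate | O1[C@](OC)(C=C(CC=C)/C1=C/C(=O)OC(C)(C)C)/C(C)=C/c1cc(OC)c(OC)c(OC)c1 | intermediate
12 | tert-butyl (2R)-4-methoxy-3-methyl-7-oxo-6-(prop-2-en-1-yl)-2-(3,4,5-trimethoxyphenyl)cyclohepta-3,5-diene-1-carboxylate (C1 left undefined: epimers and enol in equilibrium) | O=C1C(CC=C)=CC(OC)=C(C)[C@@H](c2cc(OC)c(OC)c(OC)c2)C1C(=O)OC(C)(C)C | intermediate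
13 | (1R,5S,8R,9R)-5-methoxy-9-methyl-3-(prop-2-en-1-yl)-8-(3,4,5-trimethoxyphenyl)-6-oxabicyclo[3.2.2]non-3-ene-2,7-dione | C=CCC1=C[C@@]2(OC)OC(=O)[C@@H](C1=O)[C@H](c1cc(OC)c(OC)c(OC)c1)[C@H]2C | target

## Step count and risks

Total step count: 10 (nine reactions and one resolution). Longest linear sequence: 8 steps (4 → 13, steps 3 to 10).

Steps most likely to fail:

1. Step 9 (Proposed new method). What may go wrong: C-allylation at the proximal, methoxy-bearing terminus (five-ring closure to a cyclopentenone) instead of seven-ring closure; loss of methoxide with return to aromatic furan products; erosion of the chirality transfer by face exchange or by palladium-free ionisation. Fallback (known chemistry; the seven-membered ring is then closed by conjugate addition instead of ring expansion): it sets out from 8. Dye-sensitised photooxygenation of the furan (O2, methylene blue, hν, CH2Cl2, −78 °C) and reduction of the endoperoxide with dimethyl sulfide should give the cis-ene-dione tert-butyl (4Z,7E)-7-methyl-3,6-dioxo-4-(prop-2-en-1-yl)-8-(3,4,5-trimethoxyphenyl)octa-4,7-dienoate F1. Cs2CO3 in MeCN should then effect the intramolecular 7-endo Michael addition of the β-keto ester to the aryl enone, giving rac-tert-butyl (6R,7R)-6-methyl-2,5-dioxo-3-(prop-2-en-1-yl)-7-(3,4,5-trimethoxyphenyl)cyclohept-3-ene-1-carboxylate F2, with methyl trans to aryl by equilibration next to the ketone. TFA in CH2Cl2 at 0 °C removes the tert-butyl group and the δ-keto acid should close to the bridged pseudo-acid rac-(1R,5S,8R,9R)-5-hydroxy-9-methyl-3-(prop-2-en-1-yl)-8-(3,4,5-trimethoxyphenyl)-6-oxabicyclo[3.2.2]non-3-ene-2,7-dione F3. MeOH/HC(OMe)3 with catalytic CSA converts the lactol into the methyl pseudo-ester, so the fallback comes back to the route at 13, here as the racemate, which is resolved on the chiral phase of step 8.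

2. Step 10. What may go wrong: bridging from the wrong C1 epimer (aryl syn to the enone bridge); proton delivery to C9 trans to aryl; acid-induced C1–C8 ionisation or hydrolysis of the enol ether followed by decarboxylation. Fallback (C1 is locked before bridging): it sets out from 12. NaH, then NCS in THF at −78 °C should chlorinate the β-keto ester enolate anti to the neighbouring aryl group and give tert-butyl (1S,2R)-1-chloro-4-methoxy-3-methyl-7-oxo-6-(prop-2-en-1-yl)-2-(3,4,5-trimethoxyphenyl)cyclohepta-3,5-diene-1-carboxylate F4, in which the carboxyl group is fixed cis to aryl. The acid treatment of step 10 can then bridge only from that face and should give (1S,5S,8S,9R)-1-chloro-5-methoxy-9-methyl-3-(prop-2-en-1-yl)-8-(3,4,5-trimethoxyphenyl)-6-oxabicyclo[3.2.2]non-3-ene-2,7-dione F5. Bu3SnH/AIBN in benzene at 80 °C removes the bridgehead chlorine, where the bicycle enforces retention, and the fallback comes back to the route at 13.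

3. Step 7. What may go wrong: methanol adding at the benzylic terminus of the extended cation instead of C5; over-oxidation of the electron-rich styrene unit; acid-type collapse of 10 to a cyclopentenone during the elimination. Fallback (cycloaddition instead of electron-transfer oxidation): it sets out from 8. Photooxygenation in methanol (O2, rose bengal, hν, −78 °C), that is [4+2] addition of singlet oxygen across the two furan α-carbons and methanolysis of the endoperoxide, should give tert-butyl 2-[2-hydroperoxy-5-methoxy-3-(prop-2-en-1-yl)-5-[(1E)-1-(3,4,5-trimethoxyphenyl)prop-1-en-2-yl]-2,5-dihydrofuran-2-yl]acetate F6 (the regioisomeric hydroperoxide would converge). Reduction with dimethyl sulfide and ketalisation of the hemiketal with HC(OMe)3/MeOH/PPTS leads to 9, where the fallback comes back to the route before the elimination of step 7.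

Further compounds
F1 | step 9 | tert-butyl (4Z,7E)-7-methyl-3,6-dioxo-4-(prop-2-en-1-yl)-8-(3,4,5-trimethoxyphenyl)octa-4,7-dienoate | CC(C)(C)OC(=O)CC(=O)/C(CC=C)=C\C(=O)/C(C)=C/c1cc(OC)c(OC)c(OC)c1
F2 | step 9 | rac-tert-butyl (6R,7R)-6-methyl-2,5-dioxo-3-(prop-2-en-1-yl)-7-(3,4,5-trimethoxyphenyl)cyclohept-3-ene-1-carboxylate (one enantiomer drawn, C1 undefined) | O=C1C(CC=C)=CC(=O)[C@H](C)[C@@H](c2cc(OC)c(OC)c(OC)c2)C1C(=O)OC(C)(C)C
F3 | step 9 | rac-(1R,5S,8R,9R)-5-hydroxy-9-methyl-3-(prop-2-en-1-yl)-8-(3,4,5-trimethoxyphenyl)-6-oxabicyclo[3.2.2]non-3-ene-2,7-dione (one enantiomer drawn) | C=CCC1=C[C@@]2(O)OC(=O)[C@@H](C1=O)[C@H](c1cc(OC)c(OC)c(OC)c1)[C@H]2C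
F4 | step 10 | tert-butyl (1S,2R)-1-chloro-4-methoxy-3-methyl-7-oxo-6-(prop-2-en-1-yl)-2-(3,4,5-trimethoxyphenyl)cyclohepta-3,5-diene-1-carboxylate | O=C1C(CC=C)=CC(OC)=C(C)[C@@H](c2cc(OC)c(OC)c(OC)c2)[C@@]1(Cl)C(=O)OC(C)(C)C
F5 | step 10 | (1S,5S,8S,9R)-1-chloro-5-methoxy-9-methyl-3-(prop-2-en-1-yl)-8-(3,4,5-trimethoxyphenyl)-6-oxabicyclo[3.2.2]non-3-ene-2,7-dione | C=CCC1=C[C@@]2(OC)OC(=O)[C@@](Cl)(C1=O)[C@H](c1cc(OC)c(OC)c(OC)c1)[C@H]2C
F6 | step 7 | tert-butyl 2-[2-hydroperoxy-5-methoxy-3-(prop-2-en-1-yl)-5-[(1E)-1-(3,4,5-trimethoxyphenyl)prop-1-en-2-yl]-2,5-dihydrofuran-2-yl]acetate | OOC1(CC(=O)OC(C)(C)C)OC(OC)(C=C1CC=C)/C(C)=C/c1cc(OC)c(OC)c(OC)c1
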